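The target is an unsymmetrical diaryl ether. Its only stereocentres, C7 on ring A (the phenol ring) and C7' on ring B, are both aryl(methyl)methine carbons bonded to the same 4-methylpent-3-enyl chain. The plan exploits this repeat by cutting C7–C8 and C7'–C8' together. That leads back to one homoprenylzinc reagent and a core without defined stereochemistry: the pivalate-protected bis(1-bromoethyl) diaryl ether, taken as its full stereoisomer mixture. One nickel/pybox-catalysed enantioconvergent Negishi reaction should alkylate both benzylic sites, fix both (S) centres under ligand control and deliver both trisubstituted alkenes. The core arises from two acetophenones joined by SNAr.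

Key step: step 7

Numbering: ring A carries the free OH in the target and ring B is the other ring; C7 and C7' are the benzylic methine carbons, and C8 and C8' are the chain CH2 groups bonded to them.

Assumption: the (R,R) antipode of i-Pr-pybox is taken to give the (S) configuration at both aryl(methyl)methine carbons, by analogy with the sense of induction this catalyst family shows with related π-substituted secondary halides; should a trial on a simple 1-arylethyl bromide show the opposite sense, the equally available (S,S) ligand takes its place and nothing else changes.

Step 1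
Reactants: 1 methylhydroquinone (2-methylbenzene-1,4-diol)
Product: 2 acetylmethylhydroquinone 1-(2,5-dihydroxy-4-methylphenyl)ethanone
Conditions: AcOH, BF3·OEt2, 90 °C; then H2O
Reagents that add atoms: acetic acid, CC(=O)O
Why: Friedel–Crafts C-acylation of a hydroquinone (Fries-type, through the aryl acetate) should go to the one unhindered ring position that is ortho to a hydroxyl and para to the methyl group, and should stop after one acylation because the chelated aryl ketone is deactivated.

Step 2
Reactants: 2 acetylmethylhydroquinone; 3 2'-fluoro-4'-methylacetophenone
Product: 4 diaryl ether diketone phenol 1-[5-(2-acetyl-5-methylphenoxy)-2-hydroxy-4-methylphenyl]ethanone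
Conditions: Cs2CO3 (2.2 equiv), 3 (1.0 equiv), degassed DMSO, 100 °C, argon
Reagents that add atoms: none
Why: This is a nucleophilic aromatic substitution (SNAr, addition–elimination) on a fluoride activated by its ortho acetyl group, in which the 5-oxygen should react because the 2-oxygen is chelated to and conjugated with its own acetyl group, the same bias that allows mono-O-alkylation of 2,5-dihydroxyacetophenones.

Step 3
Reactants: 4 diaryl ether diketone phenol
Product: 5 diketone pivalate 2-acetyl-4-(2-acetyl-5-methylphenoxy)-5-methylphenyl pivalate
Conditions: PivCl, Et3N, DMAP (cat.), CH2Cl2, 0 °C to rt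
Reagents that add atoms: pivaloyl chloride, CC(C)(C)C(=O)Cl
Why: DMAP-catalysed O-acylation (nucleophilic acyl-transfer catalysis) should overcome the hydrogen bond and steric demand of the remaining phenol, while the amine base is too weak to enolise the methyl ketones and start a Baker–Venkataraman acyl shift.

Step 4
Reactants: 5 diketone pivalate
Product: 6 diol pivalate 2-(1-hydroxyethyl)-4-[2-(1-hydroxyethyl)-5-methylphenoxy]-5-methylphenyl pivalate (all four stereoisomers)
Conditions: BH3·SMe2, THF, 0 °C to rt; MeOH quench
Reagents that add atoms: none
Why: Borane carbonyl reduction gives neutral alkoxyboranes instead of free alkoxides, which should suppress the pivaloyl shift from the phenol oxygen to the C7 oxygen (and the o-quinone methide collapse it opens under borohydride conditions), while the hindered aryl ester reduces far more slowly than an aryl ketone; the two carbinol centres form without control, which is harmless because step 7 erases them.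

Step 5
Reactants: 7 5-bromo-2-methylpent-2-ene
Product: 8 (4-methylpent-3-enyl)zinc bromide (titrated solution in DMA, used as such)
Conditions: Zn dust (1.5 equiv), I2 (5 mol%), DMA, 70 °C
Reagents that add atoms: zinc, [Zn]
Why: Direct insertion of iodine-activated zinc into a primary alkyl bromide in a polar amide solvent tolerates the trisubstituted alkene, and any homoallyl/cyclopropylcarbinyl radical interconversion is degenerate and returns the same chain.

Step 6
Reactants: 6 diol pivalate
Product: 9 dibromide 2-(1-bromoethyl)-4-[2-(1-bromoethyl)-5-methylphenoxy]-5-methylphenyl pivalate (all four stereoisomers)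
Conditions: PBr3 (0.8 equiv), CH2Cl2, −10 to 0 °C; cold aq NaHCO3 wash, concentrated below rt, used the same day without chromatography
Reagents that add atoms: phosphorus tribromide, BrP(Br)Br
Why: PBr3 bromination of secondary benzylic alcohols through their phosphite esters runs under acidic conditions that leave the pivalate, the diaryl ether and the aryl methyl groups alone, and its stereochemical course does not matter because both C–Br centres are erased in step 7.

Step 7
Reactants: 9 dibromide; 8 (4-methylpent-3-enyl)zinc bromide
Product: 12 2-[(2S)-6-methylhept-5-en-2-yl]-4-{5-methyl-2-[(2S)-6-methylhept-5-en-2-yl]phenoxy}-5-methylphenyl pivalate, via ring A monoalkylated bromide 10 (not isolated), via ring B monoalkylated bromide 11 (not isolated)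
Conditions: NiBr2·diglyme (20 mol%), (R,R)-i-Pr-pybox (26 mol%), 8 (3.2 equiv), DMA, 0 °C
Reagents that add atoms: none
Why: A monovalent nickel–pybox species abstracts bromine from C7–Br or C7'–Br of 9 to give a planar benzylic radical, which removes whatever configuration the halide had; the radical is trapped by the divalent (4-methylpent-3-enyl)nickel–pybox complex formed by transmetalation from 8, reductive elimination from trivalent nickel forms C7–C8 or C7'–C8', and monobromides 10 and 11 (either may form first) re-enter the same cycle. The closest known reaction type is the nickel/pybox-catalysed enantioconvergent Negishi alkylation of racemic secondary benzylic bromides by primary alkylzinc halides in DMA, run here at two such sites of one molecule. No ring is closed. Each new stereocentre, (S) at C7 and (S) at C7', is set by the chiral pocket of the C2-symmetric ligand alone during radical capture and reductive elimination, since the two carbons lie seven bonds apart and should not influence each other; the twofold reaction should also divert most wrongly set material into the (S,R)/(R,S) diastereomer, so the (S,S) product should be enantiomerically purer than a single coupling would allow. The step needs chemoselectivity for C(sp3)–Br over the aryl C–O bonds and the ester carbonyl, and cross-coupling over β-hydride elimination, loss of HBr and benzylic dimerisation. These should be secured by the low temperature, the mild organozinc nucleophile, the tridentate ligand that leaves no free site for β-hydride elimination, the acyl group on the ring A oxygen that lowers its donor power towards C7, and the meta relation of C7 to the ether oxygen on ring A that rules out intramolecular C7–C7' coupling on geometric grounds.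

Step 8
Reactants: 12 pivalate of the target
Product: 13 target 5-methyl-2-[(2S)-6-methylhept-5-en-2-yl]-4-{5-methyl-2-[(2S)-6-methylhept-5-en-2-yl]phenoxy}phenol
Conditions: K2CO3 (2 equiv), degassed MeOH, 40 °C, argon; aq NH4Cl
Reagents that add atoms: none
Why: Base-mediated methanolysis (transesterification) of an aryl ester is driven by its phenoxide leaving group and should touch neither the alkenes, the diaryl ether nor the non-acidic benzylic stereocentres.

Compound list
1 | methylhydroquinone | Cc1cc(O)ccc1O | starting material
2 | 1-(2,5-dihydroxy-4-methylphenyl)ethanone | CC(=O)c1cc(O)c(C)cc1O | intermediate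
3 | 2'-fluoro-4'-methylacetophenone | CC(=O)c1ccc(C)cc1F | starting material
4 | 1-[5-(2-acetyl-5-methylphenoxy)-2-hydroxy-4-methylphenyl]ethanone | CC(=O)c1cc(Oc2cc(C)ccc2C(C)=O)c(C)cc1O | intermediate
5 | 2-acetyl-4-(2-acetyl-5-methylphenoxy)-5-methylphenyl pivalate | CC(=O)c1cc(Oc2cc(C)ccc2C(C)=O)c(C)cc1OC(=O)C(C)(C)C | intermediate
6 | 2-(1-hydroxyethyl)-4-[2-(1-hydroxyethyl)-5-methylphenoxy]-5-methylphenyl pivalate, all stereoisomers | CC(O)c1cc(Oc2cc(C)ccc2C(C)O)c(C)cc1OC(=O)C(C)(C)C | intermediate
7 | 5-bromo-2-methylpent-2-ene | CC(C)=CCCBr | starting material
8 | (4-methylpent-3-enyl)zinc bromide | CC(C)=CCC[Zn]Br | intermediate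
9 | 2-(1-bromoethyl)-4-[2-(1-bromoethyl)-5-methylphenoxy]-5-methylphenyl pivalate, all stereoisomers | CC(Br)c1cc(Oc2cc(C)ccc2C(C)Br)c(C)cc1OC(=O)C(C)(C)C | intermediate
10 | 4-[2-(1-bromoethyl)-5-methylphenoxy]-5-methyl-2-[(2S)-6-methylhept-5-en-2-yl]phenyl pivalate, both C7' epimers | CC(C)=CCC[C@H](C)c1cc(Oc2cc(C)ccc2C(C)Br)c(C)cc1OC(=O)C(C)(C)C | intermediate
11 | 2-(1-bromoethyl)-5-methyl-4-{5-methyl-2-[(2S)-6-methylhept-5-en-2-yl]phenoxy}phenyl pivalate, both C7 epimers | CC(Br)c1cc(Oc2cc(C)ccc2[C@@H](C)CCC=C(C)C)c(C)cc1OC(=O)C(C)(C)C | intermediate
12 | 2-[(2S)-6-methylhept-5-en-2-yl]-4-{5-methyl-2-[(2S)-6-methylhept-5-en-2-yl]phenoxy}-5-methylphenyl pivalate | CC(C)=CCC[C@H](C)c1cc(Oc2cc(C)ccc2[C@@H](C)CCC=C(C)C)c(C)cc1OC(=O)C(C)(C)C | intermediate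
13 | 5-methyl-2-[(2S)-6-methylhept-5-en-2-yl]-4-{5-methyl-2-[(2S)-6-methylhept-5-en-2-yl]phenoxy}phenol | CC(C)=CCC[C@H](C)c1cc(Oc2cc(C)ccc2[C@@H](C)CCC=C(C)C)c(C)cc1O | target

Total step count: 8
Longest linear sequence: 7 steps (1, 2, 3, 4, 6, 7, 8); step 5 is a one-step branch.

Steps most likely to fail

Step 7.
- **What may go wrong:**
  - Facial selection at one or both acyclic, ortho-oxygenated benzylic radicals may be incomplete. The stereoisomers then differ only at remote centres and would be hard to separate.
  - The bromide may ionise or lose HBr in DMA.
  - The reaction may stall after the first alkylation.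
- **Fallback, from 9 back to 12:**
  - Twofold dehydrobromination of 9 with DBU in toluene at 60 °C would give 2-ethenyl-4-(2-ethenyl-5-methylphenoxy)-5-methylphenyl pivalate F1.
  - Both vinylarene units would then undergo nickel-catalysed asymmetric hydrovinylation. The conditions are [Ni(allyl)Br]2, a binaphthol-derived phosphoramidite of the antipode that gives (S), Na[B(3,5-(CF3)2C6H3)4], ethylene at 1 atm, CH2Cl2, −70 °C.
  - This would give 2-[(2S)-but-3-en-2-yl]-4-{2-[(2S)-but-3-en-2-yl]-5-methylphenoxy}-5-methylphenyl pivalate F2, with C7 and C7' set by a reaction type established for 3-arylbut-1-enes.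
  - Hydroboration of both terminal alkenes with 9-BBN-H in THF would give the bis(B-alkyl-9-borabicyclononane) adduct F3.
  - The adduct would be coupled without isolation with 1-bromo-2-methylprop-1-ene (CC(C)=CBr) in a B-alkyl Suzuki–Miyaura reaction (PdCl2(dppf), K3PO4, DMF–THF, rt to 50 °C). This returns to 12.

Step 6.
- **What may go wrong:** The electron-rich secondary benzylic bromide may ionise during work-up and concentration. That would bring loss of HBr, hydrolysis, or participation and transfer of the neighbouring pivaloyl group.
- **Fallback, from 6 back to 12, bypassing 9:**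
  - SOCl2 in CH2Cl2 at 0 °C would give 2-(1-chloroethyl)-4-[2-(1-chloroethyl)-5-methylphenoxy]-5-methylphenyl pivalate F4 as all stereoisomers. This electrophile is less prone to ionise and should survive chromatography and storage.
  - Secondary benzylic chlorides are also established partners in the nickel/pybox Negishi alkylation. Reaction of F4 with 8 under the catalyst of step 7 should therefore lead to 12.
  - The reaction would pass through the ring A monoalkylated chloride F5 and the ring B monoalkylated chloride F6, neither isolated.

Step 2.
- **What may go wrong:**
  - Substitution may be sluggish, because the ring is activated by a single acetyl group and the phenoxide is hindered.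
  - Prolonged heating would then allow base-induced aldol self-condensation of the methyl ketones, oxidation of the hydroquinone, or arylation of the wrong oxygen.
- **Fallback, from 2 back to 4:** A copper-catalysed Ullmann-type C–O coupling of 2 with commercial 2'-bromo-4'-methylacetophenone (CC(=O)c1ccc(C)cc1Br) would be used, with CuI, N,N-dimethylglycine and Cs2CO3 in dioxane at 90 °C. It does not depend on ring activation, and the ortho acetyl group assists it. No compound outside the list is made (entry F0).

Further compounds
F1 | step 7 | 2-ethenyl-4-(2-ethenyl-5-methylphenoxy)-5-methylphenyl pivalate | C=Cc1cc(Oc2cc(C)ccc2C=C)c(C)cc1OC(=O)C(C)(C)C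
F2 | step 7 | 2-[(2S)-but-3-en-2-yl]-4-{2-[(2S)-but-3-en-2-yl]-5-methylphenoxy}-5-methylphenyl pivalate | C=C[C@H](C)c1cc(Oc2cc(C)ccc2[C@@H](C)C=C)c(C)cc1OC(=O)C(C)(C)C
F3 | step 7 | bis(B-alkyl-9-borabicyclononane) adduct of F2 | C(CB1C2CCCC1CCC2)[C@H](C)c1cc(Oc2cc(C)ccc2[C@@H](C)CCB2C3CCCC2CCC3)c(C)cc1OC(=O)C(C)(C)C
F4 | step 6 | 2-(1-chloroethyl)-4-[2-(1-chloroethyl)-5-methylphenoxy]-5-methylphenyl pivalate, all stereoisomers | CC(Cl)c1cc(Oc2cc(C)ccc2C(C)Cl)c(C)cc1OC(=O)C(C)(C)C
F5 | step 6 | ring A monoalkylated chloride, both C7' epimers | CC(C)=CCC[C@H](C)c1cc(Oc2cc(C)ccc2C(C)Cl)c(C)cc1OC(=O)C(C)(C)C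
F6 | step 6 | ring B monoalkylated chloride, both C7 epimers | CC(Cl)c1cc(Oc2cc(C)ccc2[C@@H](C)CCC=C(C)C)c(C)cc1OC(=O)C(C)(C)C
F0 | step 2 | none | none
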